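The atoms are labelled as follows. The seven-membered ring is C1 (ester carbinol), C2, C3 (methyl carbinol), C4=C5, C6 (quaternary, CH3), C10 (fusion CH). The five-membered ring is C6, C7, C8, C9 (isopropyl carbinol), C10. The feature exploited is the triad C6–CH3, C10–H, C1–O: with C6 bonded to C1 instead of C10, it is the ring fusion of an angular-methyl cis-decalin. One stereospecific 1,2-shift of C6 from C1 to C10 contracts the six-membered ring holding C9 and enlarges the one holding C3. It also sets the trans C10 hydrogen and releases the C1 ketone. The precursor is a cis-decalin with free C1-OH, an equatorial C10 mesylate and silylated C3 and C9 hydroxyls.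

Key step: step 13

Conventions: the labels C1–C10 are kept for all bicyclic compounds. In the decalins ring A is C1–C2–C3–C4–C5–C6 and ring B is C1–C10–C9–C8–C7–C6. β is the face of the C6 methyl group and α is the opposite face. Read this way the target has C6-CH3 β, C9-OH β, C3-OH β, C10-H α and C1-O α.

Assumption: enantiopure (S)-Wieland–Miescher ketone is the only source of absolute configuration.

Design notes:
- (a) An equatorial C10–O bond is antiperiplanar to C9–C8 as well as to C1–C6. Alignment alone therefore cannot exclude a C8 shift, so O9 is masked and the shift is run with an aluminium reagent that can bind only to O1.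
- (b) Osmylation comes before ring A is oxidised. Only one allylic hydroxyl is then present, C3 becomes the only allylic CH2, and no β,γ-unsaturated enone is ever formed.
- (c) In the cis-decalin a methyl nucleophile would reach a C3 ketone from the β face and give the wrong epimer. Carbon is therefore introduced first (methylenation) and oxygen second (β-face epoxidation).

Step 1
Reactants: 1 (S)-Wieland–Miescher ketone
Product: 2 (4aS,5S)-5-hydroxy-4a-methyl-4,4a,5,6,7,8-hexahydronaphthalen-2(3H)-one (C5-OH β)
Conditions: NaBH4 (0.3 equiv), EtOH, −10 °C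
Reagents that add atoms: none
Why: Chemoselective borohydride reduction, in which the isolated C5 ketone is more electrophilic than the conjugated C9 ketone and hydride enters from the α face away from the angular methyl (this stereocentre is removed again in step 3).

Step 2
Reactants: 2 (4aS,5S)-5-hydroxy-4a-methyl-4,4a,5,6,7,8-hexahydronaphthalen-2(3H)-one
Product: 3 C5 β-mesylate of 2
Conditions: MsCl, Et3N, CH2Cl2, 0 °C
Reagents that add atoms: methanesulfonyl chloride CS(=O)(=O)Cl
Why: Standard sulfonylation of a secondary alcohol with retention at C5; the enone is inert.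

Step 3
Reactants: 3 C5 β-mesylate of 2
Product: 4 (R)-4a-methyl-4,4a,7,8-tetrahydronaphthalen-2(3H)-one (C9 enone; C4=C5 alkene)
Conditions: LiBr, Li2CO3, DMF, 130 °C
Reagents that add atoms: none
Why: Thermal sulfonate elimination under weakly basic conditions; C6 is quaternary, so only C4 offers β-hydrogens and C4=C5 is the only possible alkene.

Step 4
Reactants: 4 (R)-4a-methyl-4,4a,7,8-tetrahydronaphthalen-2(3H)-one
Product: 5 C9 tertiary allylic alcohol (C9-OH β; isopropyl α; C1=C10 and C4=C5 alkenes)
Conditions: iPrMgCl, CeCl3 (anhydrous), THF, −78 °C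
Reagents that add atoms: isopropylmagnesium chloride CC(C)[Mg]Cl
Why: Organocerium 1,2-addition, in which the weakly basic oxophilic reagent suppresses enolisation, β-hydride reduction and conjugate addition and attacks the half-chair enone axially on the α face opposite the pseudo-axial C6 methyl, setting C9.

Step 5
Reactants: 5 C9 tertiary allylic alcohol
Product: 7 cis-decalin triol (C1-OH; C10-OH; C9-OH all β; isopropyl α; C4=C5), via TMEDA-bound osmate ester 6 (not isolated)
Conditions: OsO4 (1.05 equiv), TMEDA, CH2Cl2, −78 °C; then aq. Na2SO3, THF, reflux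
Reagents that add atoms: osmium tetroxide O=[Os](=O)(=O)=O
Why: Hydrogen-bond-directed syn-dihydroxylation, in which the OsO4–TMEDA adduct is held by the C9 β-hydroxyl and adds to the allylic, more electron-rich C1=C10 alkene from the β face (setting C1, C10 and the cis fusion), while the undirected neopentyl C4=C5 alkene is left alone.

Step 6
Reactants: 7 cis-decalin triol
Product: 8 C10 acetate of 7
Conditions: Ac2O, DMAP, pyridine, rt
Reagents that add atoms: acetic anhydride CC(=O)OC(C)=O
Why: DMAP-catalysed acylation picks out the only secondary hydroxyl from the two hindered tertiary ones and shields it from the oxidant of step 7.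

Step 7
Reactants: 8 C10 acetate of 7
Product: 9 C3 enone of 8 (C3=O conjugated to C4=C5)
Conditions: Rh2(cap)4 (1 mol %), tBuOOH (70 % aq.), ClCH2CH2Cl, 40 °C
Reagents that add atoms: tert-butyl hydroperoxide CC(C)(C)OO
Why: Dirhodium-catalysed allylic C–H oxidation, in which C3 is the only allylic CH2 left and the allyl radical is trapped at C3 rather than at the neopentyl C5, under base-free conditions that spare the β-hydroxy ketone.

Step 8
Reactants: 9 C3 enone of 8
Product: 10 C3-methylene diene (C3=CH2; C4=C5)
Conditions: Ph3PCH3Br, KHMDS, THF, 0 °C to rt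
Reagents that add atoms: methyltriphenylphosphonium bromide C[P+](c1ccccc1)(c1ccccc1)c1ccccc1.[Br-]
Why: Wittig methylenation of the enone carbonyl; the ylide is too weak a base to form the tertiary alkoxides, so no retro-aldol cleavage is triggered, and the hindered acetate survives.

Step 9
Reactants: 10 C3-methylene diene
Product: 11 C3 spiro-epoxide (epoxide O β; CH2 α; C4=C5 kept)
Conditions: dimethyldioxirane (1.0 equiv), acetone–CH2Cl2, −20 °C
Reagents that add atoms: dimethyldioxirane CC1(C)OO1
Why: Neutral dioxirane epoxidation of the more accessible 1,1-disubstituted alkene, in which C10 stands axial on ring A (chair with equatorial isopropyl) and blocks the α face of C3, so oxygen arrives from the convex β face and sets C3.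

Step 10
Reactants: 11 C3 spiro-epoxide
Product: 12 cis-decalin tetraol (C1; C3; C9; C10 hydroxyls all β; C3-CH3 α; C4=C5)
Conditions: LiEt3BH (excess), THF, 0 °C to rt
Reagents that add atoms: none
Why: SN2 hydride opening at the unhindered epoxide CH2 turns it into the C3 methyl group without touching the β C3–O bond, and the same reagent cleaves the acetate reductively.

Step 11
Reactants: 12 cis-decalin tetraol
Product: 13 cis-decalin triol C10-mesylate
Conditions: MsCl, pyridine, DMAP (cat.), CH2Cl2, 0 °C
Reagents that add atoms: methanesulfonyl chloride CS(=O)(=O)Cl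
Why: Sulfonylation in pyridine (no sulfene) reaches only the secondary equatorial C10 hydroxyl, the three tertiary hydroxyls are inert, and the gauche cis neighbours O1 and O9 cannot close an epoxide.

Step 12
Reactants: 13 cis-decalin triol C10-mesylate
Product: 14 C3,C9-bis(triethylsilyl) ether of 13 (free C1-OH)
Conditions: TESOTf (2.2 equiv), 2,6-lutidine, CH2Cl2, −78 to −40 °C
Reagents that add atoms: triethylsilyl triflate CC[Si](CC)(CC)OS(=O)(=O)C(F)(F)F
Why: Silyl triflate silylation under steric control, in which O3 (methyl carbinol) and O9 (whose isopropyl group can turn its methine hydrogen towards oxygen) react first, while the ring-fusion O1, wedged between quaternary C6 and C10, should stay free with limited reagent.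

Step 13
Reactants: 14 C3,C9-bis(triethylsilyl) ether of 13
Product: 16 trans-fused C3,C9-bis(triethylsilyloxy)hydroazulen-C1-one (C10-H α), via chloro(ethyl)aluminium C1-alkoxide 15 (not isolated)
Conditions: Et2AlCl (2.5 equiv), CH2Cl2, −78 to −20 °C
Reagents that add atoms: none
Why: Et2AlCl first turns the free C1 hydroxyl into alkoxide 15 with loss of ethane; the metal, held next to the gauche C10 sulfonate, then pulls on the mesylate while the alkoxide oxygen pushes, so the C1–C6 σ bond, antiperiplanar to the equatorial C10–O bond in the chair with equatorial isopropyl, moves to C10 in one concerted event. This is an organoaluminium-promoted pinacol-type (semipinacol) rearrangement of a 2-mesyloxy alcohol, and the same decalin-to-hydroazulenone change is known for cis-decalin-1,2-diol monosulfonates under basic or alumina conditions. Neither ring is made by cyclisation: the five-membered ring (C6, C7, C8, C9, C10) arises by contraction of ring B and the seven-membered ring (C1 to C6 plus C10) by one-carbon enlargement of ring A, both through the single new C6–C10 bond. The only new stereocentre, C10, is set by backside displacement of the β-mesylate (inversion) while C6 migrates with retention, which places H10 anti to the C6 methyl (trans fusion). The step needs C6 to move rather than C2 or C8: C1–C2 is gauche to the leaving group, whereas C9–C8 is as well aligned as C1–C6, so O9 carries a silyl group and only O1 can carry the metal. The non-basic medium also avoids silyl transfer from O9 to the 1,3-diaxial O1, enolisation towards C2 or C10, and retro-aldol cleavage of the doubly β-oxygenated ketone.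

Step 14
Reactants: 16 trans-fused C3,C9-bis(triethylsilyloxy)hydroazulen-C1-one
Product: 17 trans-fused hydroazulen-C1-one diol (C3-OH β; C9-OH β)
Conditions: HF·pyridine, pyridine, THF, 0 °C to rt
Reagents that add atoms: none
Why: Fluoride-driven Si–O cleavage in a pyridine-buffered medium, mild enough not to dehydrate or cleave the two β-hydroxy ketone units.

Step 15
Reactants: 17 trans-fused hydroazulen-C1-one diol
Product: 18 hydroazulene triol (C1-OH α; C3-OH β; C9-OH β)
Conditions: Me4NBH(OAc)3, AcOH–MeCN, −20 °C
Reagents that add atoms: none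
Why: Evans–Saksena reduction, in which boron is bound by a β hydroxyl (O3 or O9, which reinforce each other) and hands hydride to the β face of the C1 carbonyl, so the new hydroxyl is α and anti to both directing groups.

Step 16
Reactants: 19 vanillic acid
Product: 21 4-(tert-butyldimethylsilyloxy)-3-methoxybenzoic acid, via bis-silylated vanillate 20 (not isolated)
Conditions: TBSCl (2.5 equiv), imidazole, DMF, rt; then AcOH–THF–H2O, rt
Reagents that add atoms: tert-butyldimethylsilyl chloride CC(C)(C)[Si](C)(C)Cl
Why: Exhaustive silylation followed by selective hydrolysis of the labile silyl ester leaves the phenol masked and the acid free.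

Step 17
Reactants: 18 hydroazulene triol; 21 4-(tert-butyldimethylsilyloxy)-3-methoxybenzoic acid
Product: 22 C1 ester of 18 with 21
Conditions: EDC·HCl, DMAP, CH2Cl2, rt
Reagents that add atoms: none
Why: Steglich esterification acylates only the secondary C1 hydroxyl, the two tertiary hydroxyls being inert, and the C1–O bond is untouched, so the configuration is kept.

Step 18
Reactants: 22 C1 ester of 18 with 21
Product: 23 target CNP0243386.2
Conditions: Bu4NF, AcOH, THF, 0 °C
Reagents that add atoms: none
Why: Fluoride cleavage of the aryl silyl ether, buffered with acetic acid so that the ester and the tertiary allylic alcohol do not meet basic fluoride.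

Compound list
1 | (S)-Wieland–Miescher ketone | C[C@]12CCC(=O)C=C1CCCC2=O | starting material
2 | (4aS,5S)-5-hydroxy-4a-methyl-4,4a,5,6,7,8-hexahydronaphthalen-2(3H)-one (C5-OH β) | C[C@]12CCC(=O)C=C1CCC[C@@H]2O | intermediate
3 | C5 β-mesylate of 2 | C[C@]12CCC(=O)C=C1CCC[C@@H]2OS(C)(=O)=O | intermediate
4 | (R)-4a-methyl-4,4a,7,8-tetrahydronaphthalen-2(3H)-one | C[C@]12CCC(=O)C=C1CCC=C2 | intermediate
5 | C9 tertiary allylic alcohol (C9-OH β; isopropyl α) | C[C@]12CC[C@@](O)(C(C)C)C=C1CCC=C2 | intermediate
6 | TMEDA-bound C1/C10 β-osmate ester of 5 (hexavalent osmium) | C[C@]12CC[C@@](O)(C(C)C)[C@@H]3O[Os-2]4(=O)(=O)([N+](C)(C)CC[N+]4(C)C)O[C@]13CCC=C2 | intermediate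
7 | cis-decalin triol (C1, C9, C10 hydroxyls β) | C[C@]12CC[C@@](O)(C(C)C)[C@H](O)[C@@]1(O)CCC=C2 | intermediate
8 | C10 acetate of 7 | C[C@]12CC[C@@](O)(C(C)C)[C@H](OC(C)=O)[C@@]1(O)CCC=C2 | intermediate
9 | C3 enone of 8 | C[C@]12CC[C@@](O)(C(C)C)[C@H](OC(C)=O)[C@@]1(O)CC(=O)C=C2 | intermediate
10 | C3-methylene diene | C[C@]12CC[C@@](O)(C(C)C)[C@H](OC(C)=O)[C@@]1(O)CC(=C)C=C2 | intermediate
11 | C3 spiro-epoxide (O β) | C[C@]12CC[C@@](O)(C(C)C)[C@H](OC(C)=O)[C@@]1(O)C[C@@]3(CO3)C=C2 | intermediate
12 | cis-decalin tetraol | C[C@]12CC[C@@](O)(C(C)C)[C@H](O)[C@@]1(O)C[C@](C)(O)C=C2 | intermediate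
13 | cis-decalin triol C10-mesylate | C[C@]12CC[C@@](O)(C(C)C)[C@H](OS(C)(=O)=O)[C@@]1(O)C[C@](C)(O)C=C2 | intermediate
14 | C3,C9-bis(triethylsilyl) ether of 13 (free C1-OH) | C[C@]12CC[C@@](O[Si](CC)(CC)CC)(C(C)C)[C@H](OS(C)(=O)=O)[C@@]1(O)C[C@](C)(O[Si](CC)(CC)CC)C=C2 | intermediate
15 | chloro(ethyl)aluminium C1-alkoxide of 14 | C[C@]12CC[C@@](O[Si](CC)(CC)CC)(C(C)C)[C@H](OS(C)(=O)=O)[C@@]1(O[Al](Cl)CC)C[C@](C)(O[Si](CC)(CC)CC)C=C2 | intermediate
16 | trans-fused C3,C9-bis(triethylsilyloxy)hydroazulen-C1-one | O=C1C[C@](C)(O[Si](CC)(CC)CC)C=C[C@@]2(C)CC[C@@](O[Si](CC)(CC)CC)(C(C)C)[C@H]12 | intermediate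
17 | trans-fused hydroazulen-C1-one diol | O=C1C[C@](C)(O)C=C[C@@]2(C)CC[C@@](O)(C(C)C)[C@H]12 | intermediate
18 | hydroazulene triol (C1-OH α) | O[C@H]1C[C@](C)(O)C=C[C@@]2(C)CC[C@@](O)(C(C)C)[C@H]12 | intermediate
19 | vanillic acid | COc1cc(C(=O)O)ccc1O | starting material
20 | tert-butyldimethylsilyl 4-(tert-butyldimethylsilyloxy)-3-methoxybenzoate | COc1cc(C(=O)O[Si](C)(C)C(C)(C)C)ccc1O[Si](C)(C)C(C)(C)C | intermediate
21 | 4-(tert-butyldimethylsilyloxy)-3-methoxybenzoic acid | COc1cc(C(=O)O)ccc1O[Si](C)(C)C(C)(C)C | intermediate
22 | C1 ester of 18 with 21 | COc1cc(C(=O)O[C@H]2C[C@](C)(O)C=C[C@@]3(C)CC[C@@](O)(C(C)C)[C@H]23)ccc1O[Si](C)(C)C(C)(C)C | intermediate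
23 | CNP0243386.2 | COc1cc(C(=O)O[C@H]2C[C@](C)(O)C=C[C@@]3(C)CC[C@@](O)(C(C)C)[C@H]23)ccc1O | target

Total step count: 18. Longest linear sequence: 17 (steps 1–15, 17, 18).

Steps most likely to fail

**Step 13.**
- What may go wrong: the Lewis acid may ionise the tertiary allylic C3–O bond. Alternatively the alkyl shift may be too slow in the cold, so that on warming the O9 silyl group is lost and the competing C8 shift opens.
- Fallback: change from electrophilic pull to the alkoxide-driven variant, setting out from 13 and returning at 17, which bypasses 14 to 16.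
- Exactly one equivalent of KOtBu in tBuOH–THF at 0 °C is used. The base is consumed as the sulfonate leaves, so the β-hydroxy ketone does not meet excess base.
- Silyl groups are left out on purpose, because a silyl group on O9 would hop to the 1,3-diaxial O1 alkoxide.
- The C6/C8 choice then rests on the higher migratory aptitude of the fully substituted C6. No new compound is made (F0).

**Step 12.**
- What may go wrong: O9 and O1 may not be discriminated well enough (silylation of O1, or an unreactive O9).
- Fallback: give up choosing between the two oxygens. From 13, TESCl, imidazole and DMAP in DMF cap only the least hindered O3 and give the C3 mono(triethylsilyl) ether of the triol mesylate F1.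
- One equivalent of Et3Al then ties O1 and O9 into one six-membered aluminium dialkoxide, and Et2AlCl triggers the shift.
- With both oxygens as equal donors, the tert-alkyl C6 should outrun the primary C8. This gives the C3-silylated C9-hydroxy hydroazulen-C1-one F2.
- HF·pyridine brings the sequence back to 17.

**Step 5.**
- What may go wrong: osmylation may occur from the α face or at C4=C5, if the hydrogen bond to the hindered tertiary hydroxyl cannot overcome shielding by the C6 methyl.
- Fallback: replace the syn-dihydroxylation by two hydroxyl-directed epoxidations. From 5, VO(acac)2 and tBuOOH give the C1,C10 β-epoxy alcohol F3.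
- Diethylaluminium 2,2,6,6-tetramethylpiperidide removes the only available syn hydrogen (on C2) and gives the C9,C10 β-diol with C1=C2 and C4=C5 alkenes F4.
- A second VO(acac)2/tBuOOH epoxidation, directed by the allylic C10 hydroxyl, gives the C1,C2 β-epoxide F5.
- LiEt3BH opens F5 at C2 and returns to 7.

Further compounds
F0 | step 13 | none | none
F1 | step 12 | C3 mono(triethylsilyl) ether of the triol mesylate | C[C@]12CC[C@@](O)(C(C)C)[C@H](OS(C)(=O)=O)[C@@]1(O)C[C@](C)(O[Si](CC)(CC)CC)C=C2
F2 | step 12 | C3-silylated C9-hydroxy hydroazulen-C1-one | O=C1C[C@](C)(O[Si](CC)(CC)CC)C=C[C@@]2(C)CC[C@@](O)(C(C)C)[C@H]12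
F3 | step 5 | C1,C10 β-epoxy alcohol | C[C@]12CC[C@@](O)(C(C)C)[C@@H]3O[C@]13CCC=C2
F4 | step 5 | C9,C10 β-diol with C1=C2 and C4=C5 alkenes | C[C@]12CC[C@@](O)(C(C)C)[C@H](O)C1=CCC=C2
F5 | step 5 | C1,C2 β-epoxide | C[C@]12CC[C@@](O)(C(C)C)[C@H](O)[C@]13O[C@@H]3CC=C2
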